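## Retrosynthetic overview

1. **Feature:** on the cyclobutane, C1 and C3 carry the two imide carbonyls and C2 and C4 carry the two 3,4-dimethoxyphenyl rings. Both aryl rings share a face with the C1 acyl group and lie opposite the C3 acyl group. A mirror plane through C1 and C3 makes C2 and C4 equivalent (meso, achiral), so one directing group on C1 can reach both aryl positions. This C1–C4 numbering is used in the discussion; systematic names keep their own locants.
2. **Last bonds made:** the two imide N–C(O) bonds, leading back to the 1,3-diacid (as its dichloride) and two molecules of 5,6-dihydropyridin-2(1H)-one.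
3. **Key disconnection:** the C2–aryl and C4–aryl bonds, cut in one operation. This leads back to the trans 1,3-amide ester, with the C1 carboxyl masked as its 8-aminoquinoline amide, and 4-iodo-1,2-dimethoxybenzene.
4. **First bond made:** the amide N–C(O) bond, leading back to the purchased trans half-ester and 8-aminoquinoline.
5. **Ring order:** no ring is formed. The cyclobutane, both arenes and both dihydropyridinone rings are bought intact, and the route builds two C–C bonds and their relative configuration.

Key step: step 2

Assumption: the trans half-ester is bought as a single diastereomer; any cis contaminant would be removed by chromatography or crystallisation of the quinolyl amide.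

## Route

Step 1
Reactants: 1 trans-3-(methoxycarbonyl)cyclobutane-1-carboxylic acid; 2 8-aminoquinoline
Product: 3 methyl trans-3-(quinolin-8-ylcarbamoyl)cyclobutane-1-carboxylate (amide and ester on opposite ring faces)
Conditions: EDC (1.3 equiv), DMAP (0.2 equiv), CH2Cl2, 0 °C→rt
Reagents that add atoms: none
Why: Carbodiimide amide coupling with DMAP acyl transfer joins the weakly nucleophilic aromatic amine to the free acid under nearly neutral conditions, so the methyl ester and the trans 1,3-relationship bought with 1 are carried over unchanged.

Step 2
Reactants: 3 methyl trans-3-(quinolin-8-ylcarbamoyl)cyclobutane-1-carboxylate; 4 4-iodo-1,2-dimethoxybenzene (two equivalents are incorporated)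
Product: 6 methyl 2,4-bis(3,4-dimethoxyphenyl)-3-(quinolin-8-ylcarbamoyl)cyclobutane-1-carboxylate (meso; both aryls cis to the amide and trans to the ester), via mono-aryl amide ester 5 (not isolated)
Conditions: Pd(OAc)2 (15 mol %), Ag2CO3 (2 equiv), PivOH (1 equiv), 4 (4 equiv), t-BuOH, 85 °C, sealed tube
Reagents that add atoms: none
Why: After N–H deprotonation the quinolyl amide binds divalent palladium through both nitrogens, and pivalate-assisted concerted metalation–deprotonation takes the one C2–H bond on the amide face to give a five-membered palladacycle fused to the cyclobutane; oxidative addition of 4 raises it to tetravalent palladium, C–C reductive elimination with retention gives 5, and Ag2CO3 removes iodide so that the palladium carboxylate is regenerated. Amide 5 enters the same cycle at C4, whose only reachable hydrogen is again the one cis to the amide, and this gives 6. The closest known reaction type is the 8-aminoquinoline-directed β-C(sp3)–H mono- and diarylation of cyclobutanecarboxamides with aryl iodides, so the step applies known chemistry, and no ring is closed. The new stereocentres C2 and C4 are both controlled by the palladacycle geometry, which delivers each aryl to the face of the C1 amide, while the trans C1/C3 relationship is inherited from 3. The step needs site selectivity for the β-methylenes over the transannular C3–H (also cis to the amide, but reachable only through a strained bridged six-membered palladacycle) and complete double rather than single arylation, which is helped by excess 4 and by the C3 ester lying on the face away from the incoming aryl groups. Over-reaction is excluded because 6 has no β-hydrogen left on the amide face.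

Step 3
Reactants: 6 methyl 2,4-bis(3,4-dimethoxyphenyl)-3-(quinolin-8-ylcarbamoyl)cyclobutane-1-carboxylate
Product: 7 methyl 3-[(tert-butoxycarbonyl)(quinolin-8-yl)carbamoyl]-2,4-bis(3,4-dimethoxyphenyl)cyclobutane-1-carboxylate (meso; ring configuration as in 6)
Conditions: Boc2O (4 equiv), DMAP (0.5 equiv), MeCN, rt→40 °C
Reagents that add atoms: di-tert-butyl dicarbonate, CC(C)(C)OC(=O)OC(=O)OC(C)(C)C
Why: DMAP-catalysed N-tert-butoxycarbonylation of the secondary anilide gives an N-acyl carbamate whose twisted C–N bond is activated for cleavage, and neither the ester nor any ring stereocentre takes part.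

Step 4
Reactants: 7 methyl 3-[(tert-butoxycarbonyl)(quinolin-8-yl)carbamoyl]-2,4-bis(3,4-dimethoxyphenyl)cyclobutane-1-carboxylate
Product: 10 2,4-bis(3,4-dimethoxyphenyl)cyclobutane-1,3-dicarboxylic acid (meso; aryls cis to each other; one carboxyl cis and the other trans to them), via peroxy acid methyl ester 8 (not isolated), via acid methyl ester 9 (not isolated)
Conditions: LiOH·H2O (2 equiv), 30% aq H2O2 (10 equiv), THF–H2O, 0 °C; aq Na2SO3, 0 °C; then LiOH·H2O (5 equiv), rt; wash basic phase with EtOAc; 1 M HCl to pH 2
Reagents that add atoms: hydrogen peroxide, OO (peroxy oxygens of 8, hydroxyl oxygen of the C1 carboxyl group); lithium hydroxide, [Li+].[OH-] (hydroxyl oxygen of the C3 carboxyl group)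
Why: In this hydroperoxide cleavage of an N-acyl carbamate, the small, strongly nucleophilic but weakly basic HOO− attacks the crowded C1 acyl carbonyl faster than C1–H is removed, sulfite reduces peroxy acid 8 to 9, and ordinary saponification of the C3 ester, which already sits in its favoured trans position, completes 10 with all four ring configurations kept.

Step 5
Reactants: 10 2,4-bis(3,4-dimethoxyphenyl)cyclobutane-1,3-dicarboxylic acid
Product: 11 2,4-bis(3,4-dimethoxyphenyl)cyclobutane-1,3-dicarbonyl dichloride (meso; ring configuration as in 10)
Conditions: (COCl)2 (4 equiv), DMF (cat.), CH2Cl2, 0 °C→rt; concentrate, strip with toluene; used crude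
Reagents that add atoms: oxalyl chloride, O=C(Cl)C(=O)Cl
Why: Chloroiminium (Vilsmeier-type) activation converts both acids into acid chlorides without any base, so no ketene or enolate path to C1 inversion is open, and the trans 1,3-arrangement rules out a cyclic anhydride.

Step 6
Reactants: 11 2,4-bis(3,4-dimethoxyphenyl)cyclobutane-1,3-dicarbonyl dichloride; 12 5,6-dihydropyridin-2(1H)-one (two equivalents are incorporated)
Product: 14 1,1'-{[2,4-bis(3,4-dimethoxyphenyl)cyclobutane-1,3-diyl]dicarbonyl}bis(5,6-dihydropyridin-2(1H)-one) (target; meso; both aryls cis to the C1 acyl group and trans to the C3 acyl group), via lithium lactamide 13 (not isolated)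
Conditions: 12 (2.3 equiv), n-BuLi (2.2 equiv), THF, −78 °C; then 11 in THF, −78→−20 °C; aq NH4Cl
Reagents that add atoms: n-butyllithium, [Li]CCCC (supplies only the lithium of 13; no reagent atom remains in 14)
Why: In this N-acylation of a lithium lactamide by an acid chloride (standard imide formation for N-acyl dihydropyridinones), N–H deprotonation at −78 °C outruns addition of n-BuLi to the unsaturated lactam, the nitrogen anion attacks both acyl chlorides, and the low temperature with only a slight excess of 13 should leave C1–H untouched.

## Compound list

1 | trans-3-(methoxycarbonyl)cyclobutane-1-carboxylic acid | COC(=O)[C@H]1C[C@H](C(=O)O)C1 | starting material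
2 | 8-aminoquinoline | Nc1cccc2cccnc12 | starting material
3 | methyl trans-3-(quinolin-8-ylcarbamoyl)cyclobutane-1-carboxylate | COC(=O)[C@H]1C[C@H](C(=O)Nc2cccc3cccnc23)C1 | intermediate
4 | 4-iodo-1,2-dimethoxybenzene | COc1ccc(I)cc1OC | starting material
5 | methyl 2-(3,4-dimethoxyphenyl)-3-(quinolin-8-ylcarbamoyl)cyclobutane-1-carboxylate, aryl cis to the amide and trans to the ester (racemic, one enantiomer drawn) | COc1ccc([C@H]2[C@H](C(=O)OC)C[C@H]2C(=O)Nc2cccc3cccnc23)cc1OC | intermediate
6 | methyl 2,4-bis(3,4-dimethoxyphenyl)-3-(quinolin-8-ylcarbamoyl)cyclobutane-1-carboxylate, both aryls cis to the amide and trans to the ester (meso) | COc1ccc([C@H]2[C@H](C(=O)OC)[C@@H](c3ccc(OC)c(OC)c3)[C@H]2C(=O)Nc3cccc4cccnc34)cc1OC | intermediate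
7 | methyl 3-[(tert-butoxycarbonyl)(quinolin-8-yl)carbamoyl]-2,4-bis(3,4-dimethoxyphenyl)cyclobutane-1-carboxylate, ring configuration as in 6 | COc1ccc([C@H]2[C@H](C(=O)OC)[C@@H](c3ccc(OC)c(OC)c3)[C@H]2C(=O)N(C(=O)OC(C)(C)C)c3cccc4cccnc34)cc1OC | intermediate
8 | 2,4-bis(3,4-dimethoxyphenyl)-3-(methoxycarbonyl)cyclobutane-1-carboperoxoic acid, peroxy acid group cis to both aryls (present as its lithium salt) | COc1ccc([C@H]2[C@H](C(=O)OC)[C@@H](c3ccc(OC)c(OC)c3)[C@H]2C(=O)OO)cc1OC | intermediate
9 | 2,4-bis(3,4-dimethoxyphenyl)-3-(methoxycarbonyl)cyclobutane-1-carboxylic acid, acid cis and ester trans to both aryls (present as its lithium salt) | COc1ccc([C@H]2[C@H](C(=O)OC)[C@@H](c3ccc(OC)c(OC)c3)[C@H]2C(=O)O)cc1OC | intermediate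
10 | 2,4-bis(3,4-dimethoxyphenyl)cyclobutane-1,3-dicarboxylic acid, aryls mutually cis, one carboxyl cis and one trans to them (meso) | COc1ccc([C@H]2[C@H](C(=O)O)[C@@H](c3ccc(OC)c(OC)c3)[C@H]2C(=O)O)cc1OC | intermediate
11 | 2,4-bis(3,4-dimethoxyphenyl)cyclobutane-1,3-dicarbonyl dichloride, ring configuration as in 10 | COc1ccc([C@H]2[C@H](C(=O)Cl)[C@@H](c3ccc(OC)c(OC)c3)[C@H]2C(=O)Cl)cc1OC | intermediate
12 | 5,6-dihydropyridin-2(1H)-one | O=C1C=CCCN1 | starting material
13 | lithium 6-oxo-3,6-dihydropyridin-1(2H)-ide (N-lithio derivative of 12) | [Li]N1CCC=CC1=O | intermediate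
14 | 1,1'-{[2,4-bis(3,4-dimethoxyphenyl)cyclobutane-1,3-diyl]dicarbonyl}bis(5,6-dihydropyridin-2(1H)-one), both aryls cis to the C1 acyl and trans to the C3 acyl group (meso) | COc1ccc([C@H]2[C@H](C(=O)N3CCC=CC3=O)[C@@H](c3ccc(OC)c(OC)c3)[C@H]2C(=O)N2CCC=CC2=O)cc1OC | target

Total step count: 6
Longest linear sequence: 6 steps (1 → 3 → 6 → 7 → 10 → 11 → 14)

## Steps most likely to fail

**1. Step 2.**
- What may go wrong: the sequence may stall after the first arylation, because crowding next to the new aryl ring slows the second metalation. Raising the temperature would then bring in catalyst ageing to palladium black and slow base-induced inversion at C1.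
- Fallback (sets out from 2 and 4, comes back to the route at 6): the two C–aryl bonds are made one at a time in the cis series, with an epimerisation between them.
  - Purchased cis-3-(methoxycarbonyl)cyclobutane-1-carboxylic acid F1 is coupled with 2 (EDC, DMAP, CH2Cl2) to give methyl cis-3-(quinolin-8-ylcarbamoyl)cyclobutane-1-carboxylate F2.
  - In this isomer the ester lies on the reacting face. With only a slight excess of 4 (Pd(OAc)2, Ag2CO3, PivOH, 1,1,1,3,3,3-hexafluoropropan-2-ol, 90 °C) the second, more crowded arylation should lag far enough behind for the all-cis mono-aryl amide ester F3 to be isolated.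
  - NaOMe in MeOH then equilibrates the ester-bearing carbon. The amide carbon is shielded because the amide is deprotonated at nitrogen first, and relief of the cis aryl/ester contact drives the inversion. This gives 5 as an isolated, purified compound.
  - A single directed arylation of 5 with 4 (Pd(OAc)2, Ag2CO3, PivOH, t-BuOH, 75 °C) then gives 6.

**2. Step 6.**
- What may go wrong: the basic lactamide may remove the acidic C1–H, either from the acid chloride (ketene formation) or from the imide once formed. That would invert C1 towards the less crowded arrangement. Acylation at the hindered C1 acyl chloride may also remain incomplete.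
- Fallback (sets out from 12 and 11, comes back at 14): the anionic nucleophile is replaced by a neutral silyl-transfer acylation.
  - Lactam 12 is silylated (Me3SiCl, Et3N, toluene, rt, filtration under argon) to 1-(trimethylsilyl)-5,6-dihydropyridin-2(1H)-one F4.
  - F4 is then warmed with 11 in toluene (rt→60 °C). N-silyl lactams are acylated by acid chlorides with loss of Me3SiCl, so 14 forms without any base in the flask.

**3. Step 4.**
- What may go wrong: hydroperoxide may attack the carbamate carbonyl instead of the crowded acyl carbonyl, which only returns the free amide. Hydroxide may also enolise the activated amide before cleavage, with inversion at C1.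
- Fallback (sets out from 6, bypasses 7, comes back at 10): the chelating amide is cleaved catalytically under neutral conditions.
  - Ni(tmhd)2 (tmhd = 2,2,6,6-tetramethylheptane-3,5-dionate, 10 mol %) in MeOH at 100 °C (sealed tube) effects directed methanolysis of the 8-aminoquinoline amide. The product is dimethyl 2,4-bis(3,4-dimethoxyphenyl)cyclobutane-1,3-dicarboxylate F5, and 2 is released.
  - Both esters are then cleaved with Me3SnOH (1,2-dichloroethane, 80 °C, then 1 M HCl wash), a hydrolysis suited to epimerisable esters, to give 10.

## Further compounds

F1 | step 2 | cis-3-(methoxycarbonyl)cyclobutane-1-carboxylic acid (purchased) | COC(=O)[C@H]1C[C@@H](C(=O)O)C1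
F2 | step 2 | methyl cis-3-(quinolin-8-ylcarbamoyl)cyclobutane-1-carboxylate | COC(=O)[C@H]1C[C@@H](C(=O)Nc2cccc3cccnc23)C1
F3 | step 2 | methyl 2-(3,4-dimethoxyphenyl)-3-(quinolin-8-ylcarbamoyl)cyclobutane-1-carboxylate, aryl, amide and ester all cis (racemic, one enantiomer drawn) | COc1ccc([C@H]2[C@@H](C(=O)OC)C[C@H]2C(=O)Nc2cccc3cccnc23)cc1OC
F4 | step 6 | 1-(trimethylsilyl)-5,6-dihydropyridin-2(1H)-one | C[Si](C)(C)N1CCC=CC1=O
F5 | step 4 | dimethyl 2,4-bis(3,4-dimethoxyphenyl)cyclobutane-1,3-dicarboxylate, aryls mutually cis, one ester cis and one trans to them (meso) | COc1ccc([C@H]2[C@H](C(=O)OC)[C@@H](c3ccc(OC)c(OC)c3)[C@H]2C(=O)OC)cc1OC
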